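**Retrosynthetic overview**

1. The target is 6-(3-hydroxybenzoyl)-5,7-dihydroxy-2,2-dimethyl-8-prenyl-2H-chromene (13). Ring A is bought as aldehyde 1, ring B is built second, and the pyran ring is closed last.
2. The route rests on ring B: its only hydroxyl sits on C3′, meta to the ketone-bearing C1′. Cutting C1′–C6′ and C2′–C3′ turns ring B into furan 5 (C3′ to C6′ and the oxygen) plus the two alkyne carbons (C1′, C2′) of ynone 4.
3. Ynone 4 comes from aldehyde 1 by ethynyl Grignard addition and MnO2 oxidation.
4. Endgame on ring A: cleavage of the three methyl ethers, C-prenylation (future C8), then annulation with prenal (C4a–C4 and O1–C2 bonds) to close the pyran.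

Key step: step 3

Remark: the target has no stereogenic element (the only sp3 ring carbon, C2 of the pyran, carries two methyl groups), so it is one achiral compound and no enantiocontrol is needed.

**Route**

Step 1
Reactants: 1 2,4,6-trimethoxybenzaldehyde; 2 ethynylmagnesium bromide
Product: 3 rac-1-(2,4,6-trimethoxyphenyl)prop-2-yn-1-ol
Conditions: HC≡CMgBr (1.3 equiv, 0.5 M in THF), THF, 0 °C → rt; sat. aq. NH4Cl; used crude
Reagents that add atoms: none
Why: 1,2-addition of an alkynyl Grignard reagent to a non-enolisable aryl aldehyde is fast at 0 °C; the carbinol centre forms racemic and is erased in step 2, and the acid-labile, electron-rich benzylic alcohol is kept neutral and carried on without chromatography.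

Step 2
Reactants: 3 rac-1-(2,4,6-trimethoxyphenyl)prop-2-yn-1-ol
Product: 4 1-(2,4,6-trimethoxyphenyl)prop-2-yn-1-one
Conditions: activated MnO2 (15 equiv), CH2Cl2, rt
Reagents that add atoms: none
Why: MnO2 oxidation of a benzylic, propargylic secondary alcohol to the ynone runs under neutral conditions that leave the terminal alkyne and the aryl methyl ethers untouched.

Step 3
Reactants: 4 1-(2,4,6-trimethoxyphenyl)prop-2-yn-1-one; 5 furan
Product: 7 (3-hydroxyphenyl)(2,4,6-trimethoxyphenyl)methanone, via oxanorbornadiene ketone 6 (not isolated)
Conditions: furan (10 equiv), Me2AlCl (1.2 equiv), CH2Cl2, −40 → 0 °C; cold 1 M HCl work-up; crude adduct, TsOH·H2O (20 mol%), CH2Cl2, 0 °C → rt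
Reagents that add atoms: none
Why: Me2AlCl binds the ketone oxygen of 4 (ring A, twisted out of plane by its two ortho methoxy groups, does not dampen the ynone) and furan adds across the alkyne in an asynchronous concerted [4+2] cycloaddition, its α-carbons bonding to the terminal alkyne carbon (C2′–C3′) and to the internal one (C1′–C6′); the closest known reaction type is the Lewis acid promoted Diels–Alder reaction of furans with acetylenic esters and ketones. Ring B is closed as a six-membered carbocycle by this intermolecular [4+2] annulation, two σ bonds in one event, and first appears as the oxygen-bridged diene 6. Acid then ionises the bridgehead C6′–O bond, the one next to the acyl-bearing C1′, to a pentadienyl cation with charge on C2′, C4′ and C6′ only, and loss of the proton from C3′ gives the benzene ring with the furan oxygen as the C3′ hydroxyl, which is the known acid-catalysed isomerisation of 7-oxanorbornadienes to phenols. No stereocentre has to be controlled, since the two bridgehead centres of racemic 6 vanish on aromatisation. Two selectivities are needed: cycloaddition over conjugate alkenylation of furan through its C2, favoured by low temperature, excess furan and a proton-scavenging alkylaluminium Lewis acid, and meta over ortho bridge opening, secured by the acyl group because the other ionisation would put positive charge on C1′.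

Step 4
Reactants: 7 (3-hydroxyphenyl)(2,4,6-trimethoxyphenyl)methanone
Product: 8 (3-hydroxyphenyl)(2,4,6-trihydroxyphenyl)methanone
Conditions: BBr3 (6 equiv), CH2Cl2, −78 °C → rt; MeOH then H2O
Reagents that add atoms: none
Why: Lewis acid cleavage of aryl methyl ethers by BBr3 (bromide attacks the O-complexed methyl group) should remove all three methyl groups, the two next to the ketone first through chelation, while the diaryl ketone and the ring B phenol are inert to the reagent.

Step 5
Reactants: 8 (3-hydroxyphenyl)(2,4,6-trihydroxyphenyl)methanone; 9 prenyl bromide (1-bromo-3-methylbut-2-ene)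
Product: 10 (3-hydroxyphenyl)[2,4,6-trihydroxy-3-(3-methylbut-2-en-1-yl)phenyl]methanone
Conditions: prenyl bromide (0.95 equiv), DBU (1.1 equiv), THF, 0 °C → rt; unreacted 8 recovered
Reagents that add atoms: none
Why: C-alkylation of an acylphloroglucinol monoanion: one equivalent of DBU removes only the most acidic ring A proton (the ring B phenol stays protonated), the soft ring carbon C3, equivalent to C5, attacks prenyl bromide in an SN2 reaction and the dienone re-aromatises by tautomerisation, while the slight deficit of bromide limits a second alkylation.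

Step 6
Reactants: 10 (3-hydroxyphenyl)[2,4,6-trihydroxy-3-(3-methylbut-2-en-1-yl)phenyl]methanone; 11 3-methylbut-2-enal
Product: 13 [5,7-dihydroxy-2,2-dimethyl-8-(3-methylbut-2-en-1-yl)-2H-chromen-6-yl](3-hydroxyphenyl)methanone, via ortho-quinone methide 12 (not isolated)
Conditions: 3-methylbut-2-enal (1.5 equiv), ethylenediamine diacetate (20 mol%), toluene, 110 °C
Reagents that add atoms: none
Why: Amine-catalysed Knoevenagel-type condensation of the enal at C5, the only free carbon of ring A, gives ortho-quinone methide 12, whose oxa-6π electrocyclisation closes the pyran; closure on the para oxygen O4 is expected because the neighbouring ortho hydroxyl is held in the hydrogen bond to the ketone, as in the annulation of 2,4-dihydroxyaryl ketones.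

**Compound list**

1 | 2,4,6-trimethoxybenzaldehyde | COc1cc(OC)c(C=O)c(OC)c1 | starting material
2 | ethynylmagnesium bromide | C#C[Mg]Br | starting material
3 | rac-1-(2,4,6-trimethoxyphenyl)prop-2-yn-1-ol | C#CC(O)c1c(OC)cc(OC)cc1OC | intermediate
4 | 1-(2,4,6-trimethoxyphenyl)prop-2-yn-1-one | C#CC(=O)c1c(OC)cc(OC)cc1OC | intermediate
5 | furan | c1ccoc1 | starting material
6 | 7-oxabicyclo[2.2.1]hepta-2,5-dien-2-yl(2,4,6-trimethoxyphenyl)methanone (racemic; not isolated) | COc1cc(OC)c(C(=O)C2=CC3OC2C=C3)c(OC)c1 | intermediate
7 | (3-hydroxyphenyl)(2,4,6-trimethoxyphenyl)methanone | COc1cc(OC)c(C(=O)c2cccc(O)c2)c(OC)c1 | intermediate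
8 | (3-hydroxyphenyl)(2,4,6-trihydroxyphenyl)methanone | Oc1cc(O)c(C(=O)c2cccc(O)c2)c(O)c1 | intermediate
9 | prenyl bromide (1-bromo-3-methylbut-2-ene) | CC(C)=CCBr | starting material
10 | (3-hydroxyphenyl)[2,4,6-trihydroxy-3-(3-methylbut-2-en-1-yl)phenyl]methanone | CC(C)=CCc1c(O)cc(O)c(C(=O)c2cccc(O)c2)c1O | intermediate
11 | 3-methylbut-2-enal | CC(C)=CC=O | starting material
12 | ortho-quinone methide: 3,5-dihydroxy-4-(3-hydroxybenzoyl)-6-(3-methylbut-2-en-1-ylidene)-2-(3-methylbut-2-en-1-yl)cyclohexa-2,4-dien-1-one, dimethylvinyl group on the side of the ring carbonyl (not isolated) | CC(C)=CCC1=C(O)C(C(=O)c2cccc(O)c2)=C(O)/C(=C/C=C(C)C)C1=O | intermediate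
13 | [5,7-dihydroxy-2,2-dimethyl-8-(3-methylbut-2-en-1-yl)-2H-chromen-6-yl](3-hydroxyphenyl)methanone | CC(C)=CCc1c(O)c(C(=O)c2cccc(O)c2)c(O)c2c1OC(C)(C)C=C2 | target

**Step count**

Total steps: 6. Longest linear sequence: 6 steps (1 → 13).

**Steps most likely to fail**

1. Step 3 (cycloaddition and ring opening). The Lewis acid complex may be attacked by furan C2 in a stepwise manner that ends in proton loss (conjugate alkenylation) instead of ring closure, furan may oligomerise under acid, and the bridge may open in part towards the ortho phenol. Fallback, setting out from furan 5 and returning at 7: ring B is still made from furan, but with a simpler dienophile of the same known reaction class, and ring A is attached afterwards. Furan 5 and methyl propiolate (C#CC(=O)OC) with AlCl3 in CH2Cl2 should give methyl 7-oxabicyclo[2.2.1]hepta-2,5-diene-2-carboxylate F1, which opens in the same flask to methyl 3-hydroxybenzoate F2. Saponification (NaOH, aq. MeOH, then HCl) gives 3-hydroxybenzoic acid F3. Friedel–Crafts acylation of 1,3,5-trimethoxybenzene (COc1cc(OC)cc(OC)c1) with F3 in Eaton's reagent (P2O5/MeSO3H, 60 °C) then gives benzophenone 7.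

2. Step 6 (pyran annulation). The quinone methide may close onto the ortho oxygen O6 instead of O4, which would fuse the pyran the wrong way round, next to the ketone. Fallback, setting out from 10 and returning at 13: the ring oxygen is fixed before the carbon–carbon bond is made. Copper-catalysed O-alkylation of the most acidic, non-chelated para hydroxyl of 10 with 3-chloro-3-methylbut-1-yne (CC(C)(Cl)C#C; CuCl2 cat., DBU 1.0 equiv, MeCN, 0 °C) should give (3-hydroxyphenyl)[2,6-dihydroxy-4-(2-methylbut-3-yn-2-yloxy)-3-(3-methylbut-2-en-1-yl)phenyl]methanone F5. Heating F5 in xylene at 140 °C (aryl propargyl ether Claisen rearrangement to the only free ortho carbon, 1,5-hydrogen shift, oxa-6π closure) gives 13.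

3. Step 5 (mono-C-prenylation). Two equivalent ring carbons and several oxygens compete, so alkylation may run on to the 3,5-diprenyl compound or go to oxygen, leaving a statistical mixture. Fallback, setting out from 8 and returning at 13: the last two steps are reversed so that the prenylation meets a single free ring carbon. Tetraol 8 with 3-methylbut-2-enal 11 (1.0 equiv) and ethylenediamine diacetate in toluene at 110 °C should give (5,7-dihydroxy-2,2-dimethyl-2H-chromen-6-yl)(3-hydroxyphenyl)methanone F4. C-prenylation of F4 at C8 with prenyl bromide 9 (DBU, THF, 0 °C → rt) gives 13.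

**Further compounds**

F1 | step 3 | methyl 7-oxabicyclo[2.2.1]hepta-2,5-diene-2-carboxylate (racemic; not isolated) | COC(=O)C1=CC2OC1C=C2
F2 | step 3 | methyl 3-hydroxybenzoate | COC(=O)c1cccc(O)c1
F3 | step 3 | 3-hydroxybenzoic acid | OC(=O)c1cccc(O)c1
F4 | step 5 | (5,7-dihydroxy-2,2-dimethyl-2H-chromen-6-yl)(3-hydroxyphenyl)methanone | CC1(C)C=Cc2c(O1)cc(O)c(C(=O)c1cccc(O)c1)c2O
F5 | step 6 | (3-hydroxyphenyl)[2,6-dihydroxy-4-(2-methylbut-3-yn-2-yloxy)-3-(3-methylbut-2-en-1-yl)phenyl]methanone | CC(C)=CCc1c(OC(C)(C)C#C)cc(O)c(C(=O)c2cccc(O)c2)c1O
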